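## The problem

The target 12 is a pentabrominated diphenyl ether in which two benzene rings are joined through one oxygen atom. Ring B is a 2,4-dibromophenyl group; ring A carries the aryloxy group at C1, a methoxy group at C2, hydrogen at C3 and bromine at C4, C5 and C6. There is no stereocentre and rotation about the ether bonds is free, so the whole problem is one of regiochemistry on ring A. Three adjacent bromines must be placed while C3 stays unsubstituted, although C3 is ortho to the methoxy group and one of the most reactive sites of a simple 2-aryloxyanisole. A stronger director is therefore needed at C5, from where it steers bromine to C4 and C6 and is then exchanged for bromine itself; an amino group is the natural choice. The ether bond is the second problem: aryl bromides rule out late copper- or palladium-mediated C–O coupling, halogen–metal exchange and catalytic hydrogenation, so the bond should come from an uncatalysed displacement, yet C1 is meta to C5 and a nitrogen group there cannot activate it. The answer lies in the C2 oxygen, which sits ortho to the ether carbon C1: an acetyl group placed at C2 first activates a C1 fluoride for substitution and is then converted into the C2–O bond by a Baeyer–Villiger aryl migration. The diaryl ether, the methyl ether and the aryl bromides are robust, but the nitrogen has to be masked as an amide while peracid is present, and the free anilines need care towards oxidants.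

## Retrosynthesis

**C5–Br.** The central bromine of 12 is cut first and traced back to the amino group of 2,6-dibromo-3-(2,4-dibromophenoxy)-4-methoxyaniline 10, through the diazonium salt 11. Cutting C4–Br or C6–Br first would leave no group able to direct them. C5 is the one position flanked by both and para to the blocked C2, so it is the right place for the nitrogen. The forward step is a Sandmeyer bromination of a hindered, weakly basic amine.

**C4–Br and C6–Br.** Both bonds of 10 are cut together, giving 3-(2,4-dibromophenoxy)-4-methoxyaniline 9. This removes two of the three ring A bromines and leaves a simple trisubstituted aniline. The forward bromination must go to the two positions ortho to nitrogen and leave C3 (meta to nitrogen, ortho to methoxy) and ring B alone.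

**Functional group adjustment.** Aniline 9 comes from the acetamide 8 by hydrolysis. Cutting the O–CH3 bond of 8 gives the phenol 7, which is set free from the aryl acetate 6. The amide is kept until the methyl group is on, so that only oxygen is alkylated.

**C2–O (key cut).** The aryl–oxygen bond of acetate 6 is traced back to the aryl–carbon bond of the ketone N-[4-acetyl-3-(2,4-dibromophenoxy)phenyl]acetamide 5 by a Baeyer–Villiger oxidation. The neighbouring cut, the C1–O ether bond of a guaiacol-type ring, would demand either an unactivated displacement or a metal-catalysed coupling next to aryl bromides. Turning the C2 oxygen into a carbonyl group gives C1 exactly the activation it lacks. The forward step must give aryl rather than methyl migration and must not oxidise nitrogen.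

**Nitrogen.** The acetamide of 5 is traced back through the free aminoketone 4 to the nitro ketone 3. The nitro group is inert and non-acidic during ether formation, whereas an amide N–H would be deprotonated and deactivate the ring.

**C1–O (ether).** Cutting the ether bond of 3 gives 1-(2-fluoro-4-nitrophenyl)ethanone 1 and 2,4-dibromophenol 2, both commercial. Ring B thus arrives with its two bromines already in place, and the forward reaction is a nucleophilic aromatic substitution of fluoride ortho to the acetyl group.

## Roads not taken

**Alternative 1: fourfold bromination of a bromine-free diaryl ether.** The cut removes C4–Br, C6–Br, C2'–Br and C4'–Br at once. In the forward direction 4-methoxy-3-phenoxyaniline A1 would take up four equivalents of an electrophilic bromine source to give 2,6-dibromo-3-(2,4-dibromophenoxy)-4-methoxyaniline A2, which is identical with 10, and the Sandmeyer step would follow.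
- Merits: A1 carries no halogen, so its ether bond can be made by ordinary copper-mediated O-phenylation of a nitroguaiacol. The target could be reached in about four steps, without a protecting group and without a peracid. On step count this road is better than the chosen one.
- Weak points: the four brominations are not equivalent. The positions ortho to nitrogen and the para position of ring B should react readily. The fourth bromine must enter ring B ortho to the ether oxygen, on a ring already deactivated by one bromine, in preference to C3 of ring A. Nothing in A1 secures that preference, and excess oxidant with an electron-rich aniline invites quinoid by-products.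
- Comparison: the chosen plan spends three more steps so that only two brominations remain, both ortho to the amine, with ring B fixed from the start.

**Alternative 2: oxidative cross-coupling of two bromophenols.** The cut is the ether bond O–C1 between two phenols. Anodic one-electron oxidation of 3,4,5-tribromophenol A3 and 2,4-dibromophenol 2 would join the oxygen of 2 to the ortho carbon of A3, giving 3,4,5-tribromo-2-(2,4-dibromophenoxy)phenol A4. O-Methylation would finish the synthesis.
- Merits: two steps, all bromines present from the outset, no nitrogen chemistry, and a likely parallel to the biogenesis. If it were selective, no other plan could match it.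
- Weak points: the two phenols oxidise at similar potentials, so homo-coupling of each competes statistically. Phenoxyl radicals also couple C–C and at bromine-bearing positions with loss of bromide. A4 is itself an oxidisable phenol and can be consumed or closed to a dibenzodioxin. No structural element directs the oxygen of 2 to the single required carbon.
- Comparison: the chosen plan is longer but forms every bond by a polar reaction whose regiochemistry can be predicted, and should avoid mixtures of closely related polybrominated isomers.

**Alternative 3: ring A built from a pyranone.** The cut removes C4–C5 and C5–C6. The anion of nitromethane A6 would add to 3-(2,4-dibromophenoxy)-4H-pyran-4-one A5, open the ring and reclose by nitroaldol condensation and dehydration to 2-(2,4-dibromophenoxy)-4-nitrophenol A7. Methylation and reduction would lead to 9, and steps 6 and 7 would follow.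
- Merits: oxygen at C2 and nitrogen at C5 are set in the correct para relationship in one operation. Addition at either α-carbon gives the same arene. No protecting group or peracid is needed, and only two steps separate A7 from 9.
- Weak points: A5 is not commercial. Making it raises the same problem of attaching the dibromophenoxy group to an oxygenated carbon, and would cost two or three steps. The ring transformation is established for alkyl- and acyl-substituted pyranones, whereas A5 is unsubstituted at both α-positions, carries a donor at C3, and is prone to base-induced opening without reclosure.
- Comparison: the overall length would be about the same as the chosen route, with two uncertain operations instead of well-precedented ones; the chosen plan starts from two catalogue compounds.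

Key step: step 3

## Route

Step 1
Reactants: 1 1-(2-fluoro-4-nitrophenyl)ethanone; 2 2,4-dibromophenol
Product: 3 1-[2-(2,4-dibromophenoxy)-4-nitrophenyl]ethanone
Conditions: K2CO3, DMF, 80 °C
Reagents that add atoms: none
Why: Nucleophilic aromatic substitution by addition–elimination: the ortho acetyl group stabilises the Meisenheimer adduct, the meta nitro group helps inductively, and fluoride is the best leaving group for this mechanism; ring B arrives with both bromines in place.

Step 2
Reactants: 3 1-[2-(2,4-dibromophenoxy)-4-nitrophenyl]ethanone
Product: 5 N-[4-acetyl-3-(2,4-dibromophenoxy)phenyl]acetamide, via aminoketone 4 (not isolated)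
Conditions: Fe powder, AcOH, 80 °C; then Ac2O, rt
Reagents that add atoms: acetic anhydride, CC(=O)OC(C)=O
Why: Iron in acetic acid (Béchamp-type reduction) reduces the nitro group without touching the ketone or the aryl bromides, and acetic anhydride then acylates the aniline in the same flask; the amide shields nitrogen from the peracid of step 3 while remaining a para donor.

Step 3
Reactants: 5 N-[4-acetyl-3-(2,4-dibromophenoxy)phenyl]acetamide
Product: 6 4-acetamido-2-(2,4-dibromophenoxy)phenyl acetate
Conditions: mCPBA (1.5 equiv), CF3CO2H (cat.), CH2Cl2, 0 °C to rt
Reagents that add atoms: 3-chloroperbenzoic acid (mCPBA), OOC(=O)c1cccc(Cl)c1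
Why: Baeyer–Villiger oxidation: the peracid adds to the acid-activated ketone to give the tetrahedral Criegee intermediate, and the aryl group, aligned antiperiplanar to the O–O bond, migrates from carbon to the proximal oxygen as 3-chlorobenzoate leaves, forming the C2–O bond. The closest known reaction type is the peracid oxidation of alkoxy- and acylamino-substituted acetophenones to aryl acetates. No ring is closed and no stereocentre is created. The step needs aryl rather than methyl migration, which the para acetamido and ortho aryloxy donors should secure by stabilising the positive charge that builds up in the migrating ring, methyl being the poorest migrating group. It also needs chemoselectivity for the ketone: nitrogen is present as an amide and resists N-oxidation, ring B is electron-poor, and the aryl acetate formed is less electron-rich than a free phenol and should not be oxidised further. Trifluoroacetic acid catalysis compensates for the lower electrophilicity of a carbonyl group conjugated to a para nitrogen donor.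

Step 4
Reactants: 6 4-acetamido-2-(2,4-dibromophenoxy)phenyl acetate
Product: 8 N-[3-(2,4-dibromophenoxy)-4-methoxyphenyl]acetamide, via phenol 7 (not isolated)
Conditions: K2CO3, MeOH, rt; then DMF in place of MeOH, MeI, rt
Reagents that add atoms: iodomethane, CI
Why: Carbonate in methanol cleaves the aryl acetate by transesterification far faster than the anilide, and the phenoxide is then O-methylated by iodomethane (Williamson ether synthesis); the amide N–H is too weakly acidic to be alkylated under carbonate.

Step 5
Reactants: 8 N-[3-(2,4-dibromophenoxy)-4-methoxyphenyl]acetamide
Product: 9 3-(2,4-dibromophenoxy)-4-methoxyaniline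
Conditions: 6 M HCl, 1,4-dioxane, reflux; then aq. NaOH
Reagents that add atoms: none
Why: Acid-catalysed hydrolysis of an acetanilide; the diaryl ether, the methyl ether and the aryl bromides are inert to hot aqueous HCl, and basification frees the aniline.

Step 6
Reactants: 9 3-(2,4-dibromophenoxy)-4-methoxyaniline
Product: 10 2,6-dibromo-3-(2,4-dibromophenoxy)-4-methoxyaniline
Conditions: NBS (2.05 equiv), MeCN, 0 °C to rt
Reagents that add atoms: N-bromosuccinimide, O=C1CCC(=O)N1Br
Why: Electrophilic aromatic bromination directed by the free amino group: both positions ortho to nitrogen react (C4, also para to the aryloxy oxygen, and C6), the para position C2 is blocked by the methoxy group, C3 is meta to nitrogen, and ring B is already deactivated by two bromines. Two equivalents of reagent at low temperature limit attack at C3.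

Step 7
Reactants: 10 2,6-dibromo-3-(2,4-dibromophenoxy)-4-methoxyaniline
Product: 12 1,2,3-tribromo-4-(2,4-dibromophenoxy)-5-methoxybenzene, via diazonium bromide 11 (not isolated)
Conditions: t-BuONO, CuBr2, MeCN, 0 to 60 °C
Reagents that add atoms: copper dibromide CuBr2, [Cu+2].[Br-].[Br-] (the C5 bromine); tert-butyl nitrite, CC(C)(C)ON=O (the second nitrogen of 11, which leaves again as N2)
Why: Sandmeyer bromination in its non-aqueous form: the alkyl nitrite diazotises the weakly basic amine in acetonitrile, copper-mediated electron transfer releases N2, and the aryl radical takes bromine from CuBr2. The diazonium group is meta to the aryloxy group, so no Pschorr-type closure onto ring B can occur.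

## Compound list

1 | 1-(2-fluoro-4-nitrophenyl)ethanone | CC(=O)c1ccc(cc1F)[N+](=O)[O-] | starting material
2 | 2,4-dibromophenol | Oc1ccc(Br)cc1Br | starting material
3 | 1-[2-(2,4-dibromophenoxy)-4-nitrophenyl]ethanone | CC(=O)c1ccc(cc1Oc1ccc(Br)cc1Br)[N+](=O)[O-] | intermediate
4 | 1-[4-amino-2-(2,4-dibromophenoxy)phenyl]ethanone | CC(=O)c1ccc(N)cc1Oc1ccc(Br)cc1Br | intermediate (not isolated)
5 | N-[4-acetyl-3-(2,4-dibromophenoxy)phenyl]acetamide | CC(=O)Nc1ccc(C(C)=O)c(Oc2ccc(Br)cc2Br)c1 | intermediate
6 | 4-acetamido-2-(2,4-dibromophenoxy)phenyl acetate | CC(=O)Nc1ccc(OC(C)=O)c(Oc2ccc(Br)cc2Br)c1 | intermediate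
7 | N-[3-(2,4-dibromophenoxy)-4-hydroxyphenyl]acetamide | CC(=O)Nc1ccc(O)c(Oc2ccc(Br)cc2Br)c1 | intermediate (not isolated)
8 | N-[3-(2,4-dibromophenoxy)-4-methoxyphenyl]acetamide | CC(=O)Nc1ccc(OC)c(Oc2ccc(Br)cc2Br)c1 | intermediate
9 | 3-(2,4-dibromophenoxy)-4-methoxyaniline | COc1ccc(N)cc1Oc1ccc(Br)cc1Br | intermediate
10 | 2,6-dibromo-3-(2,4-dibromophenoxy)-4-methoxyaniline | COc1cc(Br)c(N)c(Br)c1Oc1ccc(Br)cc1Br | intermediate
11 | 2,6-dibromo-3-(2,4-dibromophenoxy)-4-methoxybenzenediazonium bromide | COc1cc(Br)c([N+]#N)c(Br)c1Oc1ccc(Br)cc1Br.[Br-] | intermediate (not isolated)
12 | 1,2,3-tribromo-4-(2,4-dibromophenoxy)-5-methoxybenzene | COc1cc(Br)c(Br)c(Br)c1Oc1ccc(Br)cc1Br | target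

## Step count and risks

Total step count: 7. Longest linear sequence: 7 steps (from 1 or 2 to 12).

**Step 3 (key step).** The likeliest failure is slow addition of the peracid to a carbonyl group that the para nitrogen donor makes less electrophilic and the ortho aryloxy group crowds. Forcing conditions could then lead to ring hydroxylation or loss of the acetate.
Fallback: the oxygen is inserted by a benzylic hydroperoxide rearrangement, in which the same donors now help by stabilising a benzylic cation. It sets out from 5. MeMgBr (3 equiv, THF, 0 °C; the first equivalent deprotonates the amide) adds to the ketone to give N-[3-(2,4-dibromophenoxy)-4-(2-hydroxypropan-2-yl)phenyl]acetamide F1. H2O2 with BF3·OEt2 in CH2Cl2 at 0 °C converts the tertiary alcohol into N-[3-(2,4-dibromophenoxy)-4-(2-hydroperoxypropan-2-yl)phenyl]acetamide F2. Under the same acid F2 rearranges by aryl migration to oxygen (Hock-type rearrangement) and releases acetone; the doubly brominated ring B should not compete with hydrogen peroxide for the cation. The fallback comes back to the route at phenol 7, which is methylated as in the second half of step 4 to give 8.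

**Step 6.** The second bromination at the crowded C6, between the amino and aryloxy groups, may be overtaken by bromination at C3 ortho to the methoxy group, or by oxidation of the electron-rich aniline.
Fallback: bromination is moved to the aminoketone stage, where the acetyl group deactivates C3 and no methoxy group is present. It sets out from 4, isolated by leaving out Ac2O in step 2. NBS (2 equiv, MeCN) should give 1-[4-amino-3,5-dibromo-2-(2,4-dibromophenoxy)phenyl]ethanone F3. t-BuONO/CuBr2 converts it through 4-acetyl-2,6-dibromo-3-(2,4-dibromophenoxy)benzenediazonium bromide F4 into 1-[3,4,5-tribromo-2-(2,4-dibromophenoxy)phenyl]ethanone F5. Baeyer–Villiger oxidation with the stronger CF3CO3H is needed because the ring is now electron-poor, with only the ortho aryloxy oxygen assisting migration; it gives 3,4,5-tribromo-2-(2,4-dibromophenoxy)phenyl acetate F6. K2CO3/MeOH frees 3,4,5-tribromo-2-(2,4-dibromophenoxy)phenol F7 (the same compound as A4), and MeI/K2CO3 methylates it to 12, where the fallback rejoins the route.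

**Step 7.** Diazotisation of the weakly basic, doubly ortho-substituted amine may be slow, and the aryl radical may abstract hydrogen from the medium (hydrodediazoniation) instead of taking bromine.
Fallback: the nitrogen is replaced by an ionic route through an isolable triazene. It sets out from 10, which is diazotised without copper (t-BuONO, 48% aq. HBr, MeCN, 0 °C) to 11. The cold solution is run into diethylamine/K2CO3 to give (E)-1-[2,6-dibromo-3-(2,4-dibromophenoxy)-4-methoxyphenyl]-3,3-diethyltriaz-1-ene F8, which can be purified. Heating F8 with Me3SiBr in MeCN at 60 °C cleaves the triazene and delivers bromide to the aryl carbon, returning to the route at 12.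

**Step 1.** The hindered, weakly nucleophilic 2,4-dibromophenoxide may react slowly, so that base-induced self-condensation of the methyl ketone or attack at the nitro-bearing carbon para to the acetyl group gains ground.
Fallback: the polarity of ether formation is reversed. It sets out from 1, whose fluoride is displaced by the small, strong nucleophile hydroxide (KOH, DMSO–H2O, rt) to give 1-(2-hydroxy-4-nitrophenyl)ethanone F9. Its phenoxide (t-BuOK, THF, 40 °C) is O-arylated by metal-free ligand coupling with bis(2,4-dibromophenyl)iodonium trifluoromethanesulfonate F10, a reagent made by oxidative coupling of the two corresponding bromoarenes (mCPBA, TfOH). This comes back to the route at 3.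

## Further compounds

F1 | step 3 | N-[3-(2,4-dibromophenoxy)-4-(2-hydroxypropan-2-yl)phenyl]acetamide | CC(=O)Nc1ccc(C(C)(C)O)c(Oc2ccc(Br)cc2Br)c1
F2 | step 3 | N-[3-(2,4-dibromophenoxy)-4-(2-hydroperoxypropan-2-yl)phenyl]acetamide | CC(=O)Nc1ccc(C(C)(C)OO)c(Oc2ccc(Br)cc2Br)c1
F3 | step 6 | 1-[4-amino-3,5-dibromo-2-(2,4-dibromophenoxy)phenyl]ethanone | CC(=O)c1cc(Br)c(N)c(Br)c1Oc1ccc(Br)cc1Br
F4 | step 6 | 4-acetyl-2,6-dibromo-3-(2,4-dibromophenoxy)benzenediazonium bromide | CC(=O)c1cc(Br)c([N+]#N)c(Br)c1Oc1ccc(Br)cc1Br.[Br-]
F5 | step 6 | 1-[3,4,5-tribromo-2-(2,4-dibromophenoxy)phenyl]ethanone | CC(=O)c1cc(Br)c(Br)c(Br)c1Oc1ccc(Br)cc1Br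
F6 | step 6 | 3,4,5-tribromo-2-(2,4-dibromophenoxy)phenyl acetate | CC(=O)Oc1cc(Br)c(Br)c(Br)c1Oc1ccc(Br)cc1Br
F7 | step 6 | 3,4,5-tribromo-2-(2,4-dibromophenoxy)phenol | Oc1cc(Br)c(Br)c(Br)c1Oc1ccc(Br)cc1Br
F8 | step 7 | (E)-1-[2,6-dibromo-3-(2,4-dibromophenoxy)-4-methoxyphenyl]-3,3-diethyltriaz-1-ene | CCN(CC)/N=N/c1c(Br)cc(OC)c(Oc2ccc(Br)cc2Br)c1Br
F9 | step 1 | 1-(2-hydroxy-4-nitrophenyl)ethanone | CC(=O)c1ccc(cc1O)[N+](=O)[O-]
F10 | step 1 | bis(2,4-dibromophenyl)iodonium trifluoromethanesulfonate | Brc1ccc([I+]c2ccc(Br)cc2Br)c(Br)c1.[O-]S(=O)(=O)C(F)(F)F
A1 | alternative 1 | 4-methoxy-3-phenoxyaniline | COc1ccc(N)cc1Oc1ccccc1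
A2 | alternative 1 | 2,6-dibromo-3-(2,4-dibromophenoxy)-4-methoxyaniline | COc1cc(Br)c(N)c(Br)c1Oc1ccc(Br)cc1Br
A3 | alternative 2 | 3,4,5-tribromophenol | Oc1cc(Br)c(Br)c(Br)c1
A4 | alternative 2 | 3,4,5-tribromo-2-(2,4-dibromophenoxy)phenol | Oc1cc(Br)c(Br)c(Br)c1Oc1ccc(Br)cc1Br
A5 | alternative 3 | 3-(2,4-dibromophenoxy)-4H-pyran-4-one | O=c1ccocc1Oc1ccc(Br)cc1Br
A6 | alternative 3 | nitromethane | C[N+](=O)[O-]
A7 | alternative 3 | 2-(2,4-dibromophenoxy)-4-nitrophenol | Oc1ccc(cc1Oc1ccc(Br)cc1Br)[N+](=O)[O-]
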